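**Retrosynthetic overview**
- Target: ent-3β-hydroxylabda-7,13E-dien-15-yl 32-hydroxydotriacontanoate. The C15–O ester bond is made last; the C32 acid comes from two C16 units (Wittig, then hydrogenation).
- C9–C11 is formed by adding a C11–C15 alkyllithium (from but-3-yn-1-ol by carboalumination) to a C9 ketone. Oxidative 1,3-transposition, Luche reduction and reductive allylic transposition then set H-9 and the C7=C8 alkene.
- The feature the route rests on: ring B carries C7=C8 with the C8 methyl, C9, and the C5 stereocentre bearing C4. These are the enone carbons, the carbonyl carbon and the isopropenyl-bearing carbon of (S)-carvone; C10 is carvone C6, made quaternary by methylation and allylation.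
- Ring A (C1–C4, with the C3 carbinol and the gem-dimethyl C4) is closed by the C3–C4 bond: a hydrogen-atom-transfer radical at C4 adds to a C3 aldehyde.
- Ring order: ring B comes from the chiral pool; ring A is closed second by radical cyclisation.

Key step: step 5

Remark: the acyl group is read as 32-hydroxydotriacontanoyl (carbonyl carbon plus 31 CH2). Labdane numbering is used for the decalins; "ent-3β" means the C3 oxygen is equatorial and cis to the C10 methyl.

**Ring B and ring A (steps 1–6)**

Step 1
Reactants: 1 (S)-(+)-carvone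
Product: 3 (5S,6R)-2,6-dimethyl-5-(prop-1-en-2-yl)cyclohex-2-en-1-one (6-methylcarvone; main epimer shown; used together with its C6 epimer), via lithium enolate of carvone 2 (not isolated)
Conditions: LiN(i-Pr)2, THF, −78 °C; MeI, −78 → 0 °C
Reagents that add atoms: iodomethane, CI
Why: Kinetic α'-deprotonation gives the cross-conjugated lithium enolate, and its C-methylation (enolate alkylation, SN2) should give 6-methylcarvone, mainly with methyl trans to isopropenyl; this C6 centre is erased in step 2, so the epimers are not separated.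

Step 2
Reactants: 3 6-methylcarvone (epimer mixture); 4 allyl bromide
Product: 6 (5R,6R)-6-allyl-2,6-dimethyl-5-(prop-1-en-2-yl)cyclohex-2-en-1-one, via lithium enolate of 6-methylcarvone 5 (not isolated)
Conditions: LiN(i-Pr)2, THF, −78 → 0 °C; 4, DMPU, −78 °C → rt
Reagents that add atoms: none
Why: Enolate alkylation of the tetrasubstituted lithium enolate should occur on the face away from the neighbouring isopropenyl group, placing allyl trans and methyl cis to isopropenyl, which is the C10 configuration needed for a trans ring fusion.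

Step 3
Reactants: 6 allyl ketone
Product: 8 (5R,6R)-6-(3-hydroxypropyl)-2,6-dimethyl-5-(prop-1-en-2-yl)cyclohex-2-en-1-one, via alkylbis(3-methylbutan-2-yl)borane 7 (not isolated)
Conditions: BH3·THF, 2-methylbut-2-ene, THF, 0 °C (gives Sia2BH); 6, 0 °C; then 30% H2O2, aq. NaOAc, 0 °C → rt
Reagents that add atoms: hydrogen peroxide, OO
Why: In this hydroboration–oxidation the bulky dialkylborane should add anti-Markovnikov to the monosubstituted allyl alkene much faster than to the 1,1-disubstituted isopropenyl group or the hindered conjugated ketone, and the weakly basic peroxide oxidation avoids nucleophilic epoxidation of the enone; no stereocentre is formed.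

Step 4
Reactants: 8 hydroxy ketone
Product: 9 3-[(1R,6R)-1,3-dimethyl-2-oxo-6-(prop-1-en-2-yl)cyclohex-3-en-1-yl]propanal
Conditions: Dess–Martin periodinane, CH2Cl2, 0 °C → rt
Reagents that add atoms: none
Why: Dess–Martin oxidation should convert the primary alcohol into the aldehyde under neutral conditions without touching the enone or the two alkenes; no stereocentre is formed.

Step 5
Reactants: 9 keto aldehyde
Product: 10 ent-3β-hydroxy-11-nordrim-7-en-9-one [(4aR,6R,8aR)-6-hydroxy-2,5,5,8a-tetramethyl-4a,5,6,7,8,8a-hexahydronaphthalen-1(4H)-one]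
Conditions: Fe(acac)3 (0.3 equiv), PhSiH3 (2.5 equiv), degassed EtOH, 60 °C
Reagents that add atoms: none
Why: The iron hydride formed from Fe(acac)3, PhSiH3 and ethanol should transfer a hydrogen atom to the terminal CH2 of the isopropenyl group, creating the second C4 methyl and a tertiary C4 radical; this radical adds to the aldehyde carbon C3, and the alkoxy radical is reduced by divalent iron and protonated by ethanol, which returns the trivalent iron catalyst. The closest known reaction type is the iron-catalysed hydrogen-atom-transfer reductive cyclisation of alkene-tethered ketones, together with additions of such radicals to aldehydes, which are documented though less widely. Ring A closes in the 6-exo-trig mode (C4 radical onto C3=O), and because the C1 chain and C4 are trans on ring B only the trans-decalin can form. The new C3 stereocentre should be set by a chair transition state with the carbonyl oxygen pseudo-equatorial, helped by reversibility of the addition (β-scission of the alkoxy radical), giving the equatorial alcohol cis to the C10 methyl. The step needs hydrogen-atom transfer to the electron-rich 1,1-disubstituted alkene and not to the electron-poor trisubstituted enone alkene, and cyclisation faster than reduction of the radical; the first follows from the alkene substitution pattern, the second from the 1,5 relationship of radical and aldehyde and from the enone carbons being out of reach of C4 (only four-membered rings could form).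

Step 6
Reactants: 10 hydroxy enone
Product: 11 ent-3β-[(tert-butyldimethylsilyl)oxy]-11-nordrim-7-en-9-one
Conditions: TBSOTf, 2,6-lutidine, CH2Cl2, −78 → 0 °C
Reagents that add atoms: tert-butyldimethylsilyl trifluoromethanesulfonate, CC(C)(C)[Si](C)(C)OS(=O)(=O)C(F)(F)F
Why: Silyl ether formation with the silyl triflate and a hindered pyridine base is the usual way to protect a neopentyl-type secondary alcohol, and at low temperature the enone should not be enolised; no stereocentre changes.

**C11–C15 fragment (steps 7–11)**

Step 7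
Reactants: 12 but-3-yn-1-ol
Product: 13 1-[(but-3-yn-1-yloxy)methyl]-4-methoxybenzene
Conditions: NaH, 4-methoxybenzyl chloride, Bu4NI (cat.), THF/DMF, 0 °C → rt
Reagents that add atoms: 4-methoxybenzyl chloride, COc1ccc(CCl)cc1
Why: In this Williamson ether synthesis the alkoxide forms in preference to the acetylide and is benzylated by the activated chloride.

Step 8
Reactants: 13 alkynyl ether
Product: 16 (E)-5-[(4-methoxybenzyl)oxy]-3-methylpent-2-en-1-ol, via alkenyldimethylalane 14 (not isolated), via lithium alkenylalanate 15 (not isolated)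
Conditions: AlMe3 (2.5 equiv), Cp2ZrCl2 (0.2 equiv), CH2Cl2, 0 °C → rt; n-BuLi, THF, −78 °C; (CH2O)n, → rt; 1 M HCl, 0 °C
Reagents that add atoms: trimethylaluminium, C[Al](C)C; formaldehyde (as paraformaldehyde), C=O
Why: Negishi zirconium-catalysed carboalumination adds methyl and aluminium syn across the terminal alkyne with methyl on the internal carbon, and the alanate is hydroxymethylated with retention, which should fix the E geometry of the C13=C14 alkene.

Step 9
Reactants: 16 allylic alcohol
Product: 17 (E)-tert-butyl({5-[(4-methoxybenzyl)oxy]-3-methylpent-2-en-1-yl}oxy)dimethylsilane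
Conditions: TBSCl, imidazole, CH2Cl2, rt
Reagents that add atoms: tert-butyldimethylsilyl chloride, CC(C)(C)[Si](C)(C)Cl
Why: Imidazole-promoted silylation of an unhindered primary alcohol is reliable and leaves the ether and alkene untouched.

Step 10
Reactants: 17 bis-ether
Product: 18 (E)-5-[(tert-butyldimethylsilyl)oxy]-3-methylpent-3-en-1-ol
Conditions: DDQ, CH2Cl2/pH 7 phosphate buffer, 0 °C
Reagents that add atoms: none
Why: Oxidative cleavage of the 4-methoxybenzyl ether by DDQ (benzylic hydride abstraction, then hydrolysis of the oxocarbenium ion) in buffered wet solvent should leave the allylic silyl ether and the alkene intact.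

Step 11
Reactants: 18 homoallylic alcohol
Product: 19 (E)-tert-butyl[(5-iodo-3-methylpent-2-en-1-yl)oxy]dimethylsilane
Conditions: I2, PPh3, imidazole, CH2Cl2, 0 °C, dark
Reagents that add atoms: iodine, II
Why: Appel-type iodination (Garegg–Samuelsson conditions) replaces the primary hydroxyl by iodide through SN2 displacement of the oxyphosphonium ion without affecting the allylic silyl ether.

**Side-chain attachment and C9/Δ7 adjustment (steps 12–16)**

Step 12
Reactants: 19 homoallylic iodide; 11 silylated enone
Product: 21 ent-3β,15-bis[(tert-butyldimethylsilyl)oxy]labda-7,13E-dien-9-ol (9-hydroxyl cis to the C10 methyl expected as main epimer), via homoallylic alkyllithium 20 (not isolated)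
Conditions: 19, t-BuLi (2.1 equiv per iodide), Et2O, −78 °C; then 11, Et2O/THF, −78 → −20 °C; H2O
Reagents that add atoms: none
Why: Iodine–lithium exchange gives the primary alkyllithium, which at low temperature should undergo 1,2-addition to the hindered enone carbonyl, expected on the face opposite the axial C10 methyl; the C9 carbinol configuration does not matter because step 13 removes it.

Step 13
Reactants: 21 tertiary allylic alcohol
Product: 22 ent-3β,15-bis[(tert-butyldimethylsilyl)oxy]labda-8,13E-dien-7-one
Conditions: [C5H5NH][CrO3Cl] (pyridinium chlorochromate), 4 Å molecular sieves, CH2Cl2, rt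
Reagents that add atoms: pyridinium chlorochromate, [O-][Cr](=O)(=O)Cl.c1cc[nH+]cc1
Why: In this Dauben–Michno oxidative 1,3-transposition the tertiary allylic chromate ester should undergo a [3,3] shift to C7 and be oxidised to the 8-en-7-one, the C7 oxygen coming from chromium, which clears the C9 carbinol centre.

Step 14
Reactants: 22 enone
Product: 23 ent-3β,15-bis[(tert-butyldimethylsilyl)oxy]labda-8,13E-dien-7β-ol (7-hydroxyl cis to the C10 methyl)
Conditions: NaBH4, CeCl3·7H2O, MeOH/THF, −78 → −20 °C
Reagents that add atoms: none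
Why: Luche reduction gives 1,2-reduction of the enone, and axial hydride delivery to the half-chair ring B, from the face opposite the C10 methyl, should place the C7 hydroxyl pseudo-equatorial and cis to that methyl.

Step 15
Reactants: 23 allylic alcohol
Product: 26 ent-3β,15-bis[(tert-butyldimethylsilyl)oxy]labda-7,13E-diene, via N-allylic sulfonylhydrazine 24 (not isolated), via allylic diazene 25 (not isolated)
Conditions: 2-O2NC6H4SO2NHNH2, PPh3, DEAD, N-methylmorpholine, −30 °C → rt
Reagents that add atoms: none
Why: In this Myers reductive allylic transposition the Mitsunobu displacement inverts C7, loss of the sulfinic acid gives the monoalkyl diazene, and its retro-ene loss of N2 delivers hydrogen to C9 on the face of the C7–N bond, trans to the C10 methyl, while the alkene moves to C7=C8.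

Step 16
Reactants: 26 bis-silyl ether
Product: 27 ent-3β-[(tert-butyldimethylsilyl)oxy]labda-7,13E-dien-15-ol
Conditions: HF·pyridine, pyridine, THF, 0 °C
Reagents that add atoms: none
Why: Selective desilylation is expected because buffered HF·pyridine cleaves the unhindered primary allylic silyl ether far faster than the secondary silyl ether flanked by the quaternary C4.

**C32 acid (steps 17–23)**

Step 17
Reactants: 28 16-hydroxyhexadecanoic acid
Product: 29 16-bromohexadecanoic acid
Conditions: 48% aq. HBr, conc. H2SO4 (cat.), 100 °C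
Reagents that add atoms: hydrogen bromide, Br
Why: Acid-promoted SN2 substitution of the protonated primary alcohol by bromide, with the aqueous acid keeping the carboxyl group free.

Step 18
Reactants: 29 bromo acid
Product: 30 (15-carboxypentadecyl)triphenylphosphonium bromide
Conditions: PPh3, MeCN, reflux
Reagents that add atoms: triphenylphosphine, c1ccc(cc1)P(c1ccccc1)c1ccccc1
Why: Quaternisation (SN2) of triphenylphosphine by the primary bromide gives the Wittig salt.

Step 19
Reactants: 28 16-hydroxyhexadecanoic acid
Product: 31 methyl 16-hydroxyhexadecanoate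
Conditions: MeOH, H2SO4 (cat.), reflux
Reagents that add atoms: methanol, CO
Why: Fischer esterification in excess methanol suppresses self-esterification of the hydroxy acid.

Step 20
Reactants: 31 hydroxy ester
Product: 32 methyl 16-[(tert-butyldimethylsilyl)oxy]hexadecanoate
Conditions: TBSCl, imidazole, DMF, rt
Reagents that add atoms: tert-butyldimethylsilyl chloride, CC(C)(C)[Si](C)(C)Cl
Why: Imidazole-promoted silylation of the primary alcohol is routine.

Step 21
Reactants: 32 silyloxy ester
Product: 33 16-[(tert-butyldimethylsilyl)oxy]hexadecanal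
Conditions: i-Bu2AlH (1.05 equiv), CH2Cl2, −78 °C; aq. KNaC4H4O6
Reagents that add atoms: none
Why: Partial ester reduction with i-Bu2AlH at −78 °C should stop at the tetrahedral aluminium hemiacetal, which gives the aldehyde on work-up.

Step 22
Reactants: 30 phosphonium salt; 33 aldehyde
Product: 35 (Z)-32-[(tert-butyldimethylsilyl)oxy]dotriacont-16-enoic acid, via phosphorus ylide carboxylate 34 (not isolated)
Conditions: NaN(SiMe3)2 (2.1 equiv), THF, 0 °C; 33, −78 °C → rt; 1 M HCl to pH 4, 0 °C
Reagents that add atoms: none
Why: In this Wittig olefination two equivalents of base give the carboxylate ylide, a non-stabilised ylide that should give mainly the Z alkene; the geometry is irrelevant because step 23 saturates it.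

Step 23
Reactants: 35 alkenoic acid
Product: 36 32-[(tert-butyldimethylsilyl)oxy]dotriacontanoic acid
Conditions: H2 (1 atm), Pd/C (10 wt% palladium on carbon), EtOAc/THF, 40 °C
Reagents that add atoms: none
Why: Heterogeneous catalytic hydrogenation saturates the disubstituted alkene, and the silyl ether is stable in the aprotic solvent.

**Union and deprotection (steps 24–25)**

Step 24
Reactants: 27 allylic alcohol; 36 silyloxy acid
Product: 37 ent-3β-[(tert-butyldimethylsilyl)oxy]labda-7,13E-dien-15-yl 32-[(tert-butyldimethylsilyl)oxy]dotriacontanoate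
Conditions: DCC, DMAP (0.2 equiv), CH2Cl2, rt
Reagents that add atoms: none
Why: Steglich esterification (carbodiimide activation, acyl transfer by DMAP) of the unhindered primary allylic alcohol, with the C3 hydroxyl and the acid's ω-hydroxyl both silylated so that only the C15 ester can form.

Step 25
Reactants: 37 bis-silyl ester
Product: 38 ent-3β-hydroxylabda-7,13E-dien-15-yl 32-hydroxydotriacontanoate (3R,5S,9R,10S; target)
Conditions: HF·pyridine (excess), THF, 0 → 40 °C
Reagents that add atoms: none
Why: Fluoride-mediated desilylation with excess HF·pyridine should remove both the primary and the hindered secondary silyl ether while the weakly acidic medium spares the allylic ester and both alkenes; no stereocentre is touched.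

**Compound list**

1 | (S)-(+)-carvone | CC1=CC[C@@H](CC1=O)C(C)=C | starting material
2 | lithium enolate of carvone (O–C1=C6) | CC1=CC[C@@H](C=C1[O-])C(C)=C.[Li+] | intermediate
3 | (5S,6R)-2,6-dimethyl-5-(prop-1-en-2-yl)cyclohex-2-en-1-one (main epimer) | CC1=CC[C@H](C(C)=C)[C@@H](C)C1=O | intermediate
4 | allyl bromide | C=CCBr | starting material
5 | lithium enolate of 6-methylcarvone | CC1=CC[C@H](C(C)=C)C(C)=C1[O-].[Li+] | intermediate
6 | (5R,6R)-6-allyl-2,6-dimethyl-5-(prop-1-en-2-yl)cyclohex-2-en-1-one | CC1=CC[C@H](C(C)=C)[C@@](C)(CC=C)C1=O | intermediate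
7 | {3-[(1R,6R)-1,3-dimethyl-2-oxo-6-(prop-1-en-2-yl)cyclohex-3-en-1-yl]propyl}bis(3-methylbutan-2-yl)borane | CC1=CC[C@H](C(C)=C)[C@@](C)(CCCB(C(C)C(C)C)C(C)C(C)C)C1=O | intermediate
8 | (5R,6R)-6-(3-hydroxypropyl)-2,6-dimethyl-5-(prop-1-en-2-yl)cyclohex-2-en-1-one | CC1=CC[C@H](C(C)=C)[C@@](C)(CCCO)C1=O | intermediate
9 | 3-[(1R,6R)-1,3-dimethyl-2-oxo-6-(prop-1-en-2-yl)cyclohex-3-en-1-yl]propanal | CC1=CC[C@H](C(C)=C)[C@@](C)(CCC=O)C1=O | intermediate
10 | ent-3β-hydroxy-11-nordrim-7-en-9-one | CC1=CC[C@@H]2C(C)(C)[C@H](O)CC[C@@]2(C)C1=O | intermediate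
11 | ent-3β-[(tert-butyldimethylsilyl)oxy]-11-nordrim-7-en-9-one | CC1=CC[C@@H]2C(C)(C)[C@H](O[Si](C)(C)C(C)(C)C)CC[C@@]2(C)C1=O | intermediate
12 | but-3-yn-1-ol | C#CCCO | starting material
13 | 1-[(but-3-yn-1-yloxy)methyl]-4-methoxybenzene | C#CCCOCc1ccc(OC)cc1 | intermediate
14 | (E)-{4-[(4-methoxybenzyl)oxy]-2-methylbut-1-en-1-yl}dimethylalane | C[Al](C)/C=C(\C)CCOCc1ccc(OC)cc1 | intermediate
15 | lithium butyl{(E)-4-[(4-methoxybenzyl)oxy]-2-methylbut-1-en-1-yl}dimethylalanate | [Li+].CCCC[Al-](C)(C)/C=C(\C)CCOCc1ccc(OC)cc1 | intermediate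
16 | (E)-5-[(4-methoxybenzyl)oxy]-3-methylpent-2-en-1-ol | OC/C=C(\C)CCOCc1ccc(OC)cc1 | intermediate
17 | (E)-tert-butyl({5-[(4-methoxybenzyl)oxy]-3-methylpent-2-en-1-yl}oxy)dimethylsilane | CC(C)(C)[Si](C)(C)OC/C=C(\C)CCOCc1ccc(OC)cc1 | intermediate
18 | (E)-5-[(tert-butyldimethylsilyl)oxy]-3-methylpent-3-en-1-ol | CC(C)(C)[Si](C)(C)OC/C=C(\C)CCO | intermediate
19 | (E)-tert-butyl[(5-iodo-3-methylpent-2-en-1-yl)oxy]dimethylsilane | CC(C)(C)[Si](C)(C)OC/C=C(\C)CCI | intermediate
20 | (E)-{5-[(tert-butyldimethylsilyl)oxy]-3-methylpent-3-en-1-yl}lithium | CC(C)(C)[Si](C)(C)OC/C=C(\C)CC[Li] | intermediate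
21 | ent-3β,15-bis[(tert-butyldimethylsilyl)oxy]labda-7,13E-dien-9-ol (9-OH cis to the C10 methyl) | CC1=CC[C@@H]2C(C)(C)[C@H](O[Si](C)(C)C(C)(C)C)CC[C@@]2(C)[C@@]1(O)CC/C(C)=C/CO[Si](C)(C)C(C)(C)C | intermediate
22 | ent-3β,15-bis[(tert-butyldimethylsilyl)oxy]labda-8,13E-dien-7-one | O=C1C[C@@H]2C(C)(C)[C@H](O[Si](C)(C)C(C)(C)C)CC[C@@]2(C)C(CC/C(C)=C/CO[Si](C)(C)C(C)(C)C)=C1C | intermediate
23 | ent-3β,15-bis[(tert-butyldimethylsilyl)oxy]labda-8,13E-dien-7β-ol (7-OH cis to the C10 methyl) | O[C@@H]1C[C@@H]2C(C)(C)[C@H](O[Si](C)(C)C(C)(C)C)CC[C@@]2(C)C(CC/C(C)=C/CO[Si](C)(C)C(C)(C)C)=C1C | intermediate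
24 | N-(labda-8,13E-dien-7-yl)-2-nitrobenzenesulfonohydrazide, bis-silyl ether, C7–N trans to the C10 methyl | NN([C@H]1C[C@@H]2C(C)(C)[C@H](O[Si](C)(C)C(C)(C)C)CC[C@@]2(C)C(CC/C(C)=C/CO[Si](C)(C)C(C)(C)C)=C1C)S(=O)(=O)c1ccccc1[N+](=O)[O-] | intermediate
25 | 7-diazenyl-labda-8,13E-diene bis-silyl ether (C7–N trans to the C10 methyl) | N=N[C@H]1C[C@@H]2C(C)(C)[C@H](O[Si](C)(C)C(C)(C)C)CC[C@@]2(C)C(CC/C(C)=C/CO[Si](C)(C)C(C)(C)C)=C1C | intermediate
26 | ent-3β,15-bis[(tert-butyldimethylsilyl)oxy]labda-7,13E-diene | CC1=CC[C@@H]2C(C)(C)[C@H](O[Si](C)(C)C(C)(C)C)CC[C@@]2(C)[C@@H]1CC/C(C)=C/CO[Si](C)(C)C(C)(C)C | intermediate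
27 | ent-3β-[(tert-butyldimethylsilyl)oxy]labda-7,13E-dien-15-ol | CC1=CC[C@@H]2C(C)(C)[C@H](O[Si](C)(C)C(C)(C)C)CC[C@@]2(C)[C@@H]1CC/C(C)=C/CO | intermediate
28 | 16-hydroxyhexadecanoic acid | OCCCCCCCCCCCCCCCC(=O)O | starting material
29 | 16-bromohexadecanoic acid | BrCCCCCCCCCCCCCCCC(=O)O | intermediate
30 | (15-carboxypentadecyl)triphenylphosphonium bromide | [Br-].OC(=O)CCCCCCCCCCCCCCC[P+](c1ccccc1)(c1ccccc1)c1ccccc1 | intermediate
31 | methyl 16-hydroxyhexadecanoate | COC(=O)CCCCCCCCCCCCCCCO | intermediate
32 | methyl 16-[(tert-butyldimethylsilyl)oxy]hexadecanoate | COC(=O)CCCCCCCCCCCCCCCO[Si](C)(C)C(C)(C)C | intermediate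
33 | 16-[(tert-butyldimethylsilyl)oxy]hexadecanal | O=CCCCCCCCCCCCCCCCO[Si](C)(C)C(C)(C)C | intermediate
34 | sodium 16-(triphenyl-λ5-phosphanylidene)hexadecanoate | [Na+].[O-]C(=O)CCCCCCCCCCCCCCC=P(c1ccccc1)(c1ccccc1)c1ccccc1 | intermediate
35 | (Z)-32-[(tert-butyldimethylsilyl)oxy]dotriacont-16-enoic acid | OC(=O)CCCCCCCCCCCCCC/C=C\CCCCCCCCCCCCCCCO[Si](C)(C)C(C)(C)C | intermediate
36 | 32-[(tert-butyldimethylsilyl)oxy]dotriacontanoic acid | OC(=O)CCCCCCCCCCCCCCCCCCCCCCCCCCCCCCCO[Si](C)(C)C(C)(C)C | intermediate
37 | ent-3β-[(tert-butyldimethylsilyl)oxy]labda-7,13E-dien-15-yl 32-[(tert-butyldimethylsilyl)oxy]dotriacontanoate | CC1=CC[C@@H]2C(C)(C)[C@H](O[Si](C)(C)C(C)(C)C)CC[C@@]2(C)[C@@H]1CC/C(C)=C/COC(=O)CCCCCCCCCCCCCCCCCCCCCCCCCCCCCCCO[Si](C)(C)C(C)(C)C | intermediate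
38 | ent-3β-hydroxylabda-7,13E-dien-15-yl 32-hydroxydotriacontanoate | CC1=CC[C@@H]2C(C)(C)[C@H](O)CC[C@@]2(C)[C@@H]1CC/C(C)=C/COC(=O)CCCCCCCCCCCCCCCCCCCCCCCCCCCCCCCO | target

**Step count**

Total: 25 steps. Longest linear sequence: 13 steps (steps 1–6, 12–16, 24, 25, from (S)-carvone).

**Steps most likely to fail**

1. Step 5. The tertiary C4 radical may be quenched by a second hydrogen-atom transfer before it cyclises, the alkoxy radical may fragment back, the aldehyde may be lost to acetalisation or silane reduction, or the face selectivity at C3 may be poor. The fallback sets out from 9. Treatment with I2 and aqueous NH3 in THF should convert the aldehyde into 3-[(1R,6R)-1,3-dimethyl-2-oxo-6-(prop-1-en-2-yl)cyclohex-3-en-1-yl]propanenitrile F1. The same Fe(acac)3/PhSiH3/EtOH conditions should then give 6-exo-dig addition of the C4 radical to the nitrile carbon, a documented acceptor for such radicals, and hydrolysis of the imine on acidic work-up gives ent-11-nordrim-7-ene-3,9-dione F2. NaBH4 at low temperature should reduce the saturated C3 ketone in preference to the conjugated, more hindered C9 ketone, by axial hydride attack, giving the equatorial alcohol; the route is rejoined at 10. In this variant the C3 configuration is set in a separate ketone reduction and not in the radical step.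

2. Step 15. The Mitsunobu displacement at the hindered secondary allylic C7 may be slow, and elimination to a diene or SN2' attack would lose the stereochemical relay to C9. The fallback sets out from 23. Formylation (HCO2H, DCC, DMAP) should give ent-3β,15-bis[(tert-butyldimethylsilyl)oxy]labda-8,13E-dien-7β-yl formate F3. Pd(OAc)2 and n-Bu3P in refluxing dioxane (Tsuji–Mandai hydrogenolysis of allylic formates) should ionise the formate anti with zerovalent palladium, lose CO2 and transfer hydride from palladium to the more substituted allyl terminus C9. The hydride arrives on the face opposite the original C7–O bond, which is the same stereochemical outcome, and the route is rejoined at 26.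

3. Step 3. The borane may also attack the isopropenyl group or reduce the ketone, and the oxidative work-up may epoxidise the enone. The fallback sets out from 6 and goes directly to 9 by an aldehyde-selective, nitrite-modified Wacker oxidation (PdCl2(PhCN)2, CuCl2·2H2O, AgNO2, O2, t-BuOH/MeNO2, rt). This oxidises the monosubstituted alkene at its terminal carbon and leaves the 1,1-disubstituted and trisubstituted alkenes alone; it replaces steps 3 and 4 and makes no new compound.

Further compounds
F1 | step 5 | 3-[(1R,6R)-1,3-dimethyl-2-oxo-6-(prop-1-en-2-yl)cyclohex-3-en-1-yl]propanenitrile | CC1=CC[C@H](C(C)=C)[C@@](C)(CCC#N)C1=O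
F2 | step 5 | ent-11-nordrim-7-ene-3,9-dione | CC1=CC[C@@H]2C(C)(C)C(=O)CC[C@@]2(C)C1=O
F3 | step 15 | ent-3β,15-bis[(tert-butyldimethylsilyl)oxy]labda-8,13E-dien-7β-yl formate | O=CO[C@@H]1C[C@@H]2C(C)(C)[C@H](O[Si](C)(C)C(C)(C)C)CC[C@@]2(C)C(CC/C(C)=C/CO[Si](C)(C)C(C)(C)C)=C1C
F0 | step 3 | none | none
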